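**Plan**

- Retrosynthesis: the C7 benzoate and a C6 silyl ether are removed first. The ring bond C3–C4 is then cut, because ring atoms C1(OMe)–C2=C3(C7)–C4(OH)–C5(OBz)–C6(OH) contain the array C7(=O)–C3(=C2)–C4(OH) of a Morita–Baylis–Hillman adduct of an enal and an aldehyde. The resulting open hept-2-enedial is cut at C2=C3 (Wittig) to a D-lyxose chain.
- Forward, chain: D-lyxose is locked as its benzyl α-pyranoside, O4 is benzoylated (2,3-acetonide as temporary mask), O3 silylated and O2 methylated. Hydrogenolysis, Wittig extension at C1 and oxidation of C5 give the dialdehyde.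
- Forward, ring: the only ring (carbocycle C1–C6) closes by a PMe3-catalysed intramolecular Morita–Baylis–Hillman reaction. Luche reduction, primary benzoylation and desilylation finish the synthesis.
- Stereochemistry: C1, C6 and C5 are C2, C3 and C4 of D-lyxose and are never touched. C4 arises in the ring closure under substrate control.

Key step: step 10

Remark: carbocycles are numbered C1 (OMe), C2=C3 (C7 on C3), C4 (OH), C5 (OBz), C6 (O) throughout; sugar intermediates keep carbohydrate numbering and open-chain compounds are numbered as heptenals. D-Lyxose, benzoyl chloride and (triphenylphosphoranylidene)acetaldehyde are commercial.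

**Route**

Step 1
Reactants: 1 D-lyxose
Product: 2 benzyl α-D-lyxopyranoside
Conditions: BnOH, HCl (dry, cat.), 50 °C; crystallisation
Reagents that add atoms: benzyl alcohol, OCc1ccccc1
Why: Fischer glycosidation under thermodynamic control gives the pyranoside, and the anomeric effect together with the axial O2 favours the α-anomer as for mannose, so C1 is masked while the 2,3-cis-diol stays free.

Step 2
Reactants: 2 benzyl α-D-lyxopyranoside
Product: 3 benzyl 2,3-O-isopropylidene-α-D-lyxopyranoside
Conditions: Me2C(OMe)2, p-toluenesulfonic acid monohydrate (cat.), acetone, rt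
Reagents that add atoms: 2,2-dimethoxypropane, COC(C)(C)OC
Why: Acid-catalysed transacetalisation (acetonide formation) bridges the cis-2,3-diol as a dioxolane and cannot span the trans-3,4-diol, so only O4 remains free.

Step 3
Reactants: 3 benzyl 2,3-O-isopropylidene-α-D-lyxopyranoside; 4 benzoyl chloride
Product: 5 benzyl 4-O-benzoyl-2,3-O-isopropylidene-α-D-lyxopyranoside
Conditions: BzCl, pyridine, 4-(dimethylamino)pyridine (cat.), CH2Cl2, 0 °C → rt
Reagents that add atoms: benzoyl chloride (compound 4), O=C(Cl)c1ccccc1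
Why: Pyridine-mediated acylation (nucleophilic acyl substitution) esterifies the single free secondary hydroxyl and so places the benzoate that ends on C5 of the target.

Step 4
Reactants: 5 benzyl 4-O-benzoyl-2,3-O-isopropylidene-α-D-lyxopyranoside
Product: 6 benzyl 4-O-benzoyl-α-D-lyxopyranoside
Conditions: AcOH/H2O (4:1), 60 °C
Reagents that add atoms: none
Why: Acid-catalysed acetal hydrolysis removes the isopropylidene group, while the benzyl glycoside and the benzoate are stable to warm aqueous acetic acid and acid-promoted acyl shift across the trans-3,4 positions is slow.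

Step 5
Reactants: 6 benzyl 4-O-benzoyl-α-D-lyxopyranoside
Product: 7 benzyl 4-O-benzoyl-3-O-(tert-butyldimethylsilyl)-α-D-lyxopyranoside
Conditions: TBSCl, imidazole, DMF, 0 °C → rt
Reagents that add atoms: tert-butyldimethylsilyl chloride, CC(C)(C)[Si](C)(C)Cl
Why: Regioselective silylation of a cis-diol (imidazole-promoted silyl ether formation) should take the more accessible equatorial 3-OH in preference to the axial 2-OH, as known for α-manno- and α-rhamno-configured 2,3-diols.

Step 6
Reactants: 7 benzyl 4-O-benzoyl-3-O-(tert-butyldimethylsilyl)-α-D-lyxopyranoside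
Product: 8 benzyl 4-O-benzoyl-3-O-(tert-butyldimethylsilyl)-2-O-methyl-α-D-lyxopyranoside
Conditions: MeOTf, 2,6-di-tert-butyl-4-methylpyridine, CH2Cl2, rt → 40 °C
Reagents that add atoms: methyl trifluoromethanesulfonate, COS(=O)(=O)C(F)(F)F
Why: O-Methylation with methyl triflate and a hindered pyridine (Williamson-type alkylation without an alkoxide) etherifies the remaining hydroxyl and avoids the 1,2-silyl migration and benzoate shift that a strong base would set off.

Step 7
Reactants: 8 benzyl 4-O-benzoyl-3-O-(tert-butyldimethylsilyl)-2-O-methyl-α-D-lyxopyranoside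
Product: 9 4-O-benzoyl-3-O-(tert-butyldimethylsilyl)-2-O-methyl-D-lyxopyranose (both anomers)
Conditions: H2 (1 atm), Pd(OH)2/C, EtOAc, rt
Reagents that add atoms: none
Why: Catalytic hydrogenolysis cleaves the benzylic C–O bond of the glycoside and leaves the benzoate and the silyl ether intact, ethyl acetate being chosen to avoid acid-promoted desilylation.

Step 8
Reactants: 9 4-O-benzoyl-3-O-(tert-butyldimethylsilyl)-2-O-methyl-D-lyxopyranose; 10 (triphenylphosphoranylidene)acetaldehyde
Product: 12 (2E,4R,5R,6R)-6-benzoyloxy-5-(tert-butyldimethylsilyloxy)-7-hydroxy-4-methoxyhept-2-enal, via open-chain hydroxy aldehyde 11 (not isolated)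
Conditions: Ph3P=CHCHO, toluene, 70 °C
Reagents that add atoms: (triphenylphosphoranylidene)acetaldehyde (compound 10), O=CC=P(c1ccccc1)(c1ccccc1)c1ccccc1
Why: Wittig olefination of the lactol through its open-chain aldehyde 11 with the stabilised formyl ylide should give the E-enal under neutral conditions that do not epimerise the α-methoxy centre, as known for 2-hydroxytetrahydropyrans.

Step 9
Reactants: 12 (2E,4R,5R,6R)-6-benzoyloxy-5-(tert-butyldimethylsilyloxy)-7-hydroxy-4-methoxyhept-2-enal
Product: 13 (2E,4R,5R,6S)-6-benzoyloxy-5-(tert-butyldimethylsilyloxy)-4-methoxyhept-2-enedial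
Conditions: Dess–Martin periodinane, CH2Cl2, 0 °C → rt; used at once
Reagents that add atoms: none
Why: Dess–Martin oxidation turns the primary alcohol into the aldehyde under near-neutral conditions without touching the enal or epimerising the new α-benzoyloxy aldehyde.

Step 10
Reactants: 13 (2E,4R,5R,6S)-6-benzoyloxy-5-(tert-butyldimethylsilyloxy)-4-methoxyhept-2-enedial
Product: 16 (1R,4R,5R,6R)-5-benzoyloxy-6-(tert-butyldimethylsilyloxy)-4-hydroxy-1-methoxycyclohex-2-ene-3-carbaldehyde, via phosphonium enolate 14 (not isolated), via phosphonium alkoxide 15 (not isolated)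
Conditions: PMe3 (0.3 equiv), tert-amyl alcohol/CH2Cl2, 0 °C → rt
Reagents that add atoms: none
Why: PMe3 adds in conjugate fashion to C2 of the enal to give phosphonium enolate 14, the enolate carbon C3 attacks the C4 aldehyde to give the cyclic phosphonium alkoxide 15, and proton transfer from C3 (relayed by the alcohol cosolvent) followed by E1cB loss of PMe3 restores C2=C3 and frees the catalyst. The closest known reaction type is the phosphine- or amine-catalysed intramolecular Morita–Baylis–Hillman cyclisation of hept-2-enedials and of the related enone and enethioate aldehydes to 6-hydroxycyclohex-1-ene carbonyl compounds. The carbocycle C1–C6 closes through the new C3–C4 bond in a 6-(enolexo)-exo-trig aldol mode. The new stereocentre C4 is set by the substrate: in a chair-like transition state with the C5 benzoate and the C6 silyl ether equatorial and the C1 methoxy group axial, the C3–C4 bond forms anti to the C5–O bond (polar Felkin–Anh) and the carbonyl oxygen takes the pseudo-axial site on the C6 side, which also keeps it clear of the exocyclic enolate (allylic 1,3-strain), so the C4 hydroxyl should end cis to the C5 benzoate (4R). The step needs the catalyst to engage only the enal and the aldol to outrun base-type side reactions (loss of the C6 silyloxy group, epimerisation at C5); the substrate secures the first because the enal is its only Michael acceptor and C3 the only carbon that becomes nucleophilic, and the non-basic phosphine at or below room temperature secures the second.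

Step 11
Reactants: 16 (1R,4R,5R,6R)-5-benzoyloxy-6-(tert-butyldimethylsilyloxy)-4-hydroxy-1-methoxycyclohex-2-ene-3-carbaldehyde
Product: 17 (1R,4R,5R,6R)-5-benzoyloxy-6-(tert-butyldimethylsilyloxy)-3-(hydroxymethyl)-1-methoxycyclohex-2-en-4-ol
Conditions: NaBH4, CeCl3·7H2O, MeOH, −40 °C; AcOH quench
Reagents that add atoms: none
Why: Luche reduction delivers hydride 1,2 to the enal so that C2=C3 is kept, and the low temperature and acidic quench suppress base-induced benzoate migration; no stereocentre is formed.

Step 12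
Reactants: 17 (1R,4R,5R,6R)-5-benzoyloxy-6-(tert-butyldimethylsilyloxy)-3-(hydroxymethyl)-1-methoxycyclohex-2-en-4-ol; 4 benzoyl chloride
Product: 18 (1R,4R,5R,6R)-5-benzoyloxy-3-(benzoyloxymethyl)-6-(tert-butyldimethylsilyloxy)-1-methoxycyclohex-2-en-4-ol
Conditions: BzCl (1.05 equiv), 2,4,6-collidine, CH2Cl2, −40 → 0 °C
Reagents that add atoms: benzoyl chloride (compound 4), O=C(Cl)c1ccccc1
Why: Selective acylation of a primary over a secondary alcohol: at low temperature with a weak hindered base the unhindered primary allylic hydroxyl is esterified, while the C4 hydroxyl, flanked by the C5 benzoate and the C3 substituent, is left.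

Step 13
Reactants: 18 (1R,4R,5R,6R)-5-benzoyloxy-3-(benzoyloxymethyl)-6-(tert-butyldimethylsilyloxy)-1-methoxycyclohex-2-en-4-ol
Product: 19 (1R,4R,5R,6R)-5-benzoyloxy-3-(benzoyloxymethyl)-1-methoxycyclohex-2-ene-4,6-diol (target, CNP0349013.4)
Conditions: HF·pyridine, pyridine, THF, 0 °C → rt
Reagents that add atoms: none
Why: Fluoride-mediated desilylation under buffered, weakly acidic conditions cleaves the Si–O bond without forming an alkoxide that would let the C5 benzoate move to O4 or O6.

**Compound list**

1 | D-lyxose | O=C[C@@H](O)[C@@H](O)[C@H](O)CO | starting material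
2 | benzyl α-D-lyxopyranoside | c1ccccc1CO[C@@H]1[C@@H](O)[C@@H](O)[C@H](O)CO1 | intermediate
3 | benzyl 2,3-O-isopropylidene-α-D-lyxopyranoside | c1ccccc1CO[C@@H]1[C@@H](OC2(C)C)[C@@H](O2)[C@H](O)CO1 | intermediate
4 | benzoyl chloride | O=C(Cl)c1ccccc1 | starting material
5 | benzyl 4-O-benzoyl-2,3-O-isopropylidene-α-D-lyxopyranoside | c1ccccc1CO[C@@H]1[C@@H](OC2(C)C)[C@@H](O2)[C@H](OC(=O)c2ccccc2)CO1 | intermediate
6 | benzyl 4-O-benzoyl-α-D-lyxopyranoside | c1ccccc1CO[C@@H]1[C@@H](O)[C@@H](O)[C@H](OC(=O)c2ccccc2)CO1 | intermediate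
7 | benzyl 4-O-benzoyl-3-O-(tert-butyldimethylsilyl)-α-D-lyxopyranoside | c1ccccc1CO[C@@H]1[C@@H](O)[C@@H](O[Si](C)(C)C(C)(C)C)[C@H](OC(=O)c2ccccc2)CO1 | intermediate
8 | benzyl 4-O-benzoyl-3-O-(tert-butyldimethylsilyl)-2-O-methyl-α-D-lyxopyranoside | c1ccccc1CO[C@@H]1[C@@H](OC)[C@@H](O[Si](C)(C)C(C)(C)C)[C@H](OC(=O)c2ccccc2)CO1 | intermediate
9 | 4-O-benzoyl-3-O-(tert-butyldimethylsilyl)-2-O-methyl-D-lyxopyranose (both anomers) | OC1[C@@H](OC)[C@@H](O[Si](C)(C)C(C)(C)C)[C@H](OC(=O)c2ccccc2)CO1 | intermediate
10 | (triphenylphosphoranylidene)acetaldehyde | O=CC=P(c1ccccc1)(c1ccccc1)c1ccccc1 | starting material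
11 | 4-O-benzoyl-3-O-(tert-butyldimethylsilyl)-2-O-methyl-aldehydo-D-lyxose (open-chain form of 9, not isolated) | O=C[C@@H](OC)[C@@H](O[Si](C)(C)C(C)(C)C)[C@H](OC(=O)c1ccccc1)CO | intermediate
12 | (2E,4R,5R,6R)-6-benzoyloxy-5-(tert-butyldimethylsilyloxy)-7-hydroxy-4-methoxyhept-2-enal | O=C/C=C/[C@@H](OC)[C@@H](O[Si](C)(C)C(C)(C)C)[C@H](OC(=O)c1ccccc1)CO | intermediate
13 | (2E,4R,5R,6S)-6-benzoyloxy-5-(tert-butyldimethylsilyloxy)-4-methoxyhept-2-enedial | O=C/C=C/[C@@H](OC)[C@@H](O[Si](C)(C)C(C)(C)C)[C@H](OC(=O)c1ccccc1)C=O | intermediate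
14 | phosphonium enolate: PMe3 adduct of 13 at C2, enolate over C3–C7 (zwitterion, not isolated) | [O-]C=CC([P+](C)(C)C)[C@@H](OC)[C@@H](O[Si](C)(C)C(C)(C)C)[C@H](OC(=O)c1ccccc1)C=O | intermediate
15 | phosphonium alkoxide: cyclised aldol adduct with PMe3 on C2, CHO on C3 and alkoxide on C4 (zwitterion, not isolated) | CO[C@@H]1C([P+](C)(C)C)C(C=O)[C@@H]([O-])[C@@H](OC(=O)c2ccccc2)[C@@H]1O[Si](C)(C)C(C)(C)C | intermediate
16 | (1R,4R,5R,6R)-5-benzoyloxy-6-(tert-butyldimethylsilyloxy)-4-hydroxy-1-methoxycyclohex-2-ene-3-carbaldehyde | CO[C@@H]1C=C(C=O)[C@@H](O)[C@@H](OC(=O)c2ccccc2)[C@@H]1O[Si](C)(C)C(C)(C)C | intermediate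
17 | (1R,4R,5R,6R)-5-benzoyloxy-6-(tert-butyldimethylsilyloxy)-3-(hydroxymethyl)-1-methoxycyclohex-2-en-4-ol | CO[C@@H]1C=C(CO)[C@@H](O)[C@@H](OC(=O)c2ccccc2)[C@@H]1O[Si](C)(C)C(C)(C)C | intermediate
18 | (1R,4R,5R,6R)-5-benzoyloxy-3-(benzoyloxymethyl)-6-(tert-butyldimethylsilyloxy)-1-methoxycyclohex-2-en-4-ol | CO[C@@H]1C=C(COC(=O)c2ccccc2)[C@@H](O)[C@@H](OC(=O)c2ccccc2)[C@@H]1O[Si](C)(C)C(C)(C)C | intermediate
19 | (1R,4R,5R,6R)-5-benzoyloxy-3-(benzoyloxymethyl)-1-methoxycyclohex-2-ene-4,6-diol | CO[C@@H]1C=C(COC(=O)c2ccccc2)[C@@H](O)[C@@H](OC(=O)c2ccccc2)[C@@H]1O | target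

**Step count**

Total step count: 13. Longest linear sequence: 13 steps, from D-lyxose 1 to target 19.

**Steps most likely to fail**

Step 10. The aldehyde may be attacked on its other face, so that the C4 hydroxyl ends trans to the C5 benzoate. The zwitterion may also act as a base and cause loss of the C6 silyloxy group or epimerisation at C5. The fallback corrects C4 after ring closure, by hydride delivery instead of by the aldol face. It sets out from dialdehyde 13: the closure is run as in step 10, and the C4-epimeric hydroxy aldehyde F1 is taken through the conditions of steps 11 and 12 to the C4-epimeric diol F2 and the C4-epimeric primary benzoate F3. Dess–Martin oxidation of the secondary allylic hydroxyl gives the cyclohexenone F4. Corey–Bakshi–Shibata reduction with catecholborane and (R)-1-methyl-3,3-diphenyltetrahydro-1H,3H-pyrrolo[1,2-c][1,3,2]oxazaborole at −78 °C, with the alkenyl arm acting as the larger group, is expected to give the 4R alcohol. This reagent control is less secure than usual because the other arm is also branched. The product is compound 18, where the route is rejoined.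

Step 8. The weakly nucleophilic formyl ylide meets only the small open-chain fraction 11, so the enal formed may be olefinated a second time. The freed primary hydroxyl may also add to the enal in an oxa-Michael closure or take over the benzoyl group from O4. The fallback replaces the aldehyde by a thioester as the activating group of the alkene. It sets out from lactol 9: S-ethyl (triphenylphosphoranylidene)thioacetate in toluene at 70 °C gives the hydroxy enethioate F5, which cannot be olefinated again and is a weaker Michael acceptor. Dess–Martin oxidation gives the formyl enethioate F6. PMe3 in CH2Cl2 closes the same C3–C4 bond by the known intramolecular Morita–Baylis–Hillman reaction of enethioates, giving the cyclohexene thioester F7. Fukuyama reduction (Et3SiH, Pd/C, acetone, rt) then gives aldehyde 16, where the route is rejoined.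

Step 5. Silylation may divide between O3 and O2, and the silyl group may move between the two cis oxygens. The fallback sets the regiochemistry through a tin acetal instead of relying on intrinsic reactivity. It sets out from diol 6: Bu2SnO in refluxing toluene with removal of water gives the 2,3-O-dibutylstannylene acetal F8, in which the equatorial O3 is the activated oxygen. TBSCl at rt then silylates O3, and hydrolytic work-up returns to compound 7.

**Further compounds**

F1 | step 10 | (1R,4S,5R,6R)-5-benzoyloxy-6-(tert-butyldimethylsilyloxy)-4-hydroxy-1-methoxycyclohex-2-ene-3-carbaldehyde (C4 epimer of 16) | CO[C@@H]1C=C(C=O)[C@H](O)[C@@H](OC(=O)c2ccccc2)[C@@H]1O[Si](C)(C)C(C)(C)C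
F2 | step 10 | (1R,4S,5R,6R)-5-benzoyloxy-6-(tert-butyldimethylsilyloxy)-3-(hydroxymethyl)-1-methoxycyclohex-2-en-4-ol (C4 epimer of 17) | CO[C@@H]1C=C(CO)[C@H](O)[C@@H](OC(=O)c2ccccc2)[C@@H]1O[Si](C)(C)C(C)(C)C
F3 | step 10 | (1R,4S,5R,6R)-5-benzoyloxy-3-(benzoyloxymethyl)-6-(tert-butyldimethylsilyloxy)-1-methoxycyclohex-2-en-4-ol (C4 epimer of 18) | CO[C@@H]1C=C(COC(=O)c2ccccc2)[C@H](O)[C@@H](OC(=O)c2ccccc2)[C@@H]1O[Si](C)(C)C(C)(C)C
F4 | step 10 | (1R,5S,6R)-5-benzoyloxy-3-(benzoyloxymethyl)-6-(tert-butyldimethylsilyloxy)-1-methoxycyclohex-2-en-4-one | CO[C@@H]1C=C(COC(=O)c2ccccc2)C(=O)[C@@H](OC(=O)c2ccccc2)[C@@H]1O[Si](C)(C)C(C)(C)C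
F5 | step 8 | S-ethyl (2E,4R,5R,6R)-6-benzoyloxy-5-(tert-butyldimethylsilyloxy)-7-hydroxy-4-methoxyhept-2-enethioate | CCSC(=O)/C=C/[C@@H](OC)[C@@H](O[Si](C)(C)C(C)(C)C)[C@H](OC(=O)c1ccccc1)CO
F6 | step 8 | S-ethyl (2E,4R,5R,6S)-6-benzoyloxy-5-(tert-butyldimethylsilyloxy)-4-methoxy-7-oxohept-2-enethioate | CCSC(=O)/C=C/[C@@H](OC)[C@@H](O[Si](C)(C)C(C)(C)C)[C@H](OC(=O)c1ccccc1)C=O
F7 | step 8 | S-ethyl (1R,4R,5R,6R)-5-benzoyloxy-6-(tert-butyldimethylsilyloxy)-4-hydroxy-1-methoxycyclohex-2-ene-3-carbothioate | CO[C@@H]1C=C(C(=O)SCC)[C@@H](O)[C@@H](OC(=O)c2ccccc2)[C@@H]1O[Si](C)(C)C(C)(C)C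
F8 | step 5 | benzyl 4-O-benzoyl-2,3-O-(dibutylstannylene)-α-D-lyxopyranoside | c1ccccc1CO[C@@H]1[C@@H](O[Sn]2(CCCC)CCCC)[C@@H](O2)[C@H](OC(=O)c2ccccc2)CO1
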